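What is left of Q at the end of a flask is not among the readings, but the readings give it.

all flasks: X 0.20 M

| flask | Q | remark | time |
|---|---|---|---|
| Sunday's | 0.17 M | run made earlier |  |
| Monday's | 0.22 M | run made earlier |  |
| Wednesday's | 0.34 M | run made earlier |  |
| west | 0.160 M |  | 4.0 h |
| south-east | 0.240 M |  | 4.0 h |
| south | 0.360 M |  | 4.0 h |

| run | time / h | D / % | X / % | Z / % | J / % |
|---|---|---|---|---|---|
| Sunday's | 0.333 | 0 | 96.4 | 3.4 | 0 |
| Sunday's | 1.00 | 2.2 | 90.7 | 4.1 | 2.1 |
| Sunday's | 2.00 | 4.3 | 82.6 | 4.9 | 3.6 |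
| Sunday's | 3.00 | 6.9 | 77.0 | 4.7 | 7.1 |
| Sunday's | 4.00 | 11.0 | 71.6 | 3.7 | 7.7 |
| Monday's | 0.333 | 1.5 | 95.8 | 3.6 | 0.1 |
| Monday's | 0.667 | 1.4 | 93.1 | 4.7 | 1.2 |
| Monday's | 1.00 | 1.9 | 86.9 | 5.5 | 2.7 |
| Monday's | 2.00 | 5.1 | 78.4 | 4.9 | 7.1 |
| Monday's | 4.00 | 11.6 | 65.9 | 5.5 | 12.4 |
| Wednesday's | 0.833 | 2.6 | 84.6 | 6.0 | 5.1 |
| Wednesday's | 1.50 | 4.5 | 74.7 | 7.3 | 10.0 |
| Wednesday's | 2.50 | 9.0 | 62.7 | 4.7 | 15.7 |
| Wednesday's | 3.00 | 10.1 | 59.2 | 4.8 | 17.2 |
| Wednesday's | 4.00 | 13.0 | 52.2 | 5.1 | 20.7 |

(scatter of a reading: 0.5 percentage points)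

- which of these there is most of at the end, counted by the X in it, west (Z / D / J / X)
- which of these there is most of at the end, counted by the X in it, south-east (Z / D / J / X)
- which of these there is most of at the end, counted by the X in it, south (Z / D / J / X)
- final amount of the leader among these, as a percentage of the X charged, in west
- final amount of the leader among these, as a percentage of the X charged, in south-east
- final amount of the leader among these, as a percentage of the X charged, in south

- a reading or a percentage of J counts all its forms, free or not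
- a reading of X is of its free form alone

Each Z holds one Q and each J two, and D is assumed here to hold one. A reading of J counts its bound forms, so bound J enters the balance too. Q spent is therefore [X] as charged times the fractions D plus Z plus two J. At 4.0 h this leaves 64.6% of the charge on Sunday, 61.9% on Monday and 65.0% on Wednesday. Their mean, 63.8%, is the Q share left, the free Q at the end over the Q charged.

The Wednesday charge is twice Sunday's, yet the share stays close, and a share independent of the charge marks a pseudo-first-order fall of Q at fixed [X]. West holds less Q than X, so Q is its limiting reagent, but the share still leaves 0.102 M free there.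

So mean [Q] scales with the charge, and the negative logarithm of the X fraction should too. Over [Q] as charged it reads 1.92 M⁻¹ on average. This reckoning gives X 73.5%, 63.0% and 50.0% in west, south-east and south.

The forecast names X, X and X as leaders there, at 73%, 63% and 50.5%, and reads: “X loss is roughly first order in Q”.

The flasks give X, X and X, at 73.7%, 63.2% and 50.6%.

    Z + Q ⇌ L + J (K = 1.80, k = 0.00120 M⁻¹ s⁻¹)
    X + Q ⇌ L + Z (K = 0.260, k = 1.50 × 10⁻⁴ M⁻¹ s⁻¹)
    L → E (k = 2.20 × 10⁻⁵ s⁻¹)
    X + J ⇌ G, settled at all times (K = 6.70 M⁻¹)
    Z → D (k = 1.70 × 10⁻⁴ s⁻¹)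

In south, X + Q → L + Z had 66% of its turnover up to the end behind it at 2.00 h. Meanwhile Z went from 6.35% at 0.800 h to 5.31% at the end, made over used 0.971, as J reached 21.7% and D 13.7%. The Q share left stands at 62%, 63% and 65% in west, south-east and south, against 63.8% from the readings.

A neighbour flask is south with 0.50 M of X, so Q stands at 0.720 equiv to X. If the fall of Q scales with [X], the share is raised to the power 2.50, which gives 32.6%. That neighbour flask keeps 39% of its Q, 6 percentage points above the reckoning, and 60% of its X unbound.

Readings and results were generated by integration with constants of no real substance; the scatter is artificial.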